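I take the bis adduct to cost two equivalents of coupling partner: I count one taken when starting material is consumed and a second when bis adduct forms. That gives a budget.

common to all: starting material 0.050 M

| flask | coupling partner | remark | time |
|---|---|---|---|
| alpha | 1.1 equiv | the very flask that is asked about, followed so far |  |
| delta | 1.7 equiv | run made earlier |  |
| flask | 1.10 equiv |  | 5.0 min |

| run | time / min | bis adduct / % | starting material / % |
|---|---|---|---|
| alpha | 0.667 | 6.8 | 59.5 |
| alpha | 1.33 | 10.7 | 39.4 |
| alpha | 2.00 | 13.0 | 34.7 |
| alpha | 2.50 | 13.6 | 31.0 |
| alpha | 3.00 | 13.1 | 30.1 |
| alpha | 4.00 | 11.8 | 24.0 |
| delta | 0.200 | 3.2 | 73.5 |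
| delta | 0.333 | 6.2 | 61.0 |
| delta | 0.500 | 8.0 | 49.3 |
| delta | 0.833 | 18.5 | 36.8 |
| delta | 1.50 | 25.0 | 22.7 |
| delta | 2.50 | 26.7 | 12.7 |

(readings scatter by 1 percentage point)
- Saturday's: at 5.0 min take out 90% of the bis adduct then present, then wait 5.0 min
- Thursday's: at 5.0 min add coupling partner, 100% of the amount charged, then wait 5.0 min
- Wednesday's: at 5.0 min add starting material, 50.0% of the amount charged, then wait 5.0 min
- Tuesday's: change nothing and wait 5.0 min more
- what is taken out of bis adduct is counted as made
- the analysis behind the earlier runs scatters by 1 percentage point, standard deviation
- additions bring no volume worth counting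
* bis adduct, in percent of the starting material first charged, at 5.0 min
* which option adds most bis adduct ("none" when 2 percentage points or less is all one gets) (Saturday's / Thursday's / Wednesday's / Tuesday's / none)
* bis adduct present, with what was taken out counted in, in percent of the starting material first charged, after Saturday's
* bis adduct present, with what was taken out counted in, in percent of the starting material first charged, after Tuesday's

I read the alpha table down its bis adduct column. It climbs to 13.6% at 2.50 min, then reads 11.8% at 4.00 min. I take that fall to mean that something removes bis adduct in alpha.

The last alpha row shows how much. Of 1.1 equiv of partner, the starting material has taken 76.0%, which leaves a budget of 34.0% for bis adduct ever made. The table reads 11.8% of bis adduct there, so by these readings up to 22.2% has gone. I leave free partner uncounted, which makes that an upper estimate. Adding the bis column over time, row by row, gives 0.418 min of the whole charge held as bis adduct.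

So the loss constant k, the share of bis adduct lost per minute, has the upper estimate 0.531 /min. With making ignored, my low estimate for the flask at 5.0 min is 6.94%.

The forecast says 11% at that time, 8.3% after Tuesday's, 15.3% after Saturday's, and picks Thursday's, reasoning that “bis formation must be offset by a loss of bis”.

The flask gives 8.07% at 5.0 min and 7.88% after Saturday's, and Thursday's wins, adding 7.4 percentage points. At 5.00 min bis adduct in the flask is made at 0.338 of the rate at which it is used up, each step taken net, so it is made more slowly than it is used up.

    starting material + coupling partner → first product (k = 0.340 /M/s)
    coupling partner + first product → bis adduct (k = 0.220 /M/s)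
    bis adduct → over-reaction product (k = 0.00730 /s)

Applied to 8.07% with making ignored, k gives 0.567% after Tuesday's, and the flask gives 1.43%.

For the flask left until 20 min, k with making ignored gives 0.00280%. The computed value is 0.0248%, hardly any of the bis adduct at 5.0 min.

The numbers in the tables are calculated for substances that don't exist; the scatter is artificial.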